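**Retrosynthetic overview** (C1–C15 = carbon chain of the target counted from the alkyne terminus; ring carbons are C6–C10)
- Target ⇒ C1 desilylation and C9–OH → C9–Br (inversion) ⇒ 2,6-trans oxane alcohol, whose C11–C12 bond is made by a nickel-catalysed reductive alkyl–alkenyl coupling of an iodomethyl oxane with (E)-2-bromo-1-iodobut-1-ene.
- The only ring (the oxane) is formed once, by hydroxyl-directed 6-exo iodoetherification of an acyclic chloro diol; this sets C10 and delivers the CH2I handle.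
- The acyclic chloro diol comes from the union of an α-chloro lactol (C6–C11) with an α-alkynyl allylboronate (C1–C5); this new allylboration sets C6 and the Z-enyne in one step.
- The lactol comes from (R)-5-(hydroxymethyl)butyrolactone (C9 from the chiral pool, C7–Cl by trans-selective enolate chlorination); the boronate comes from two Matteson steps; the dihaloalkene from but-1-yne and IBr.

Assumption: Matteson homologation of the (S,S)-diol vinylboronate is taken to give the (1R)-chloride (mirror of the established (R,R)-diol → (1S) sense); if the sense were opposite, the (R,R)-diol would be used.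

**Step 1**
Reactants: 1 (5R)-5-(hydroxymethyl)oxolan-2-one
Product: 3 (5R)-5-ethenyloxolan-2-one, via (2R)-5-oxooxolane-2-carbaldehyde 2 (not isolated)
Conditions: (COCl)2, DMSO, CH2Cl2, −78 °C; Et3N; then Ph3P=CH2 (from Ph3PCH3Br, KN(SiMe3)2, THF), −78 → 0 °C
Reagents that add atoms: methyltriphenylphosphonium bromide, C[P+](c1ccccc1)(c1ccccc1)c1ccccc1.[Br-]
Why: Swern oxidation followed in the same flask by Wittig methylenation avoids isolating the water-soluble, epimerisable aldehyde 2, and the C9 stereocentre is carried over unchanged from the chiral pool.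

**Step 2**
Reactants: 3 (5R)-5-ethenyloxolan-2-one
Product: 5 (3S,5R)-3-chloro-5-ethenyloxolan-2-one, via lithium enolate 4 (not isolated)
Conditions: LiN(SiMe3)2, THF, −78 °C; then N-chlorosuccinimide, −78 °C
Reagents that add atoms: N-chlorosuccinimide, O=C1CCC(=O)N1Cl
Why: Electrophilic α-chlorination of a lactone enolate, in which the chlorine donor approaches the planar enolate anti to the C5 vinyl group and so sets C7 as the 3,5-trans (3S) chloride (minor cis isomer removed by chromatography).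

**Step 3**
Reactants: 5 (3S,5R)-3-chloro-5-ethenyloxolan-2-one
Product: 6 (3S,5R)-3-chloro-5-ethenyloxolan-2-ol (anomeric mixture)
Conditions: i-Bu2AlH, CH2Cl2, −78 °C; aq. KNaC4H4O6
Reagents that add atoms: none
Why: Partial reduction of a γ-lactone to its lactol with i-Bu2AlH at −78 °C, which touches no stereocentre of the target.

**Step 4**
Reactants: 7 vinylmagnesium bromide
Product: 9 (4S,5S)-4,5-dicyclohexyl-2-ethenyl-1,3,2-dioxaborolane, via ethenylboronic acid 8 (not isolated)
Conditions: B(OMe)3, THF, −78 °C; aq. HCl; then (1S,2S)-1,2-dicyclohexylethane-1,2-diol, MgSO4, Et2O, 25 °C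
Reagents that add atoms: trimethyl borate, COB(OC)OC; (1S,2S)-1,2-dicyclohexylethane-1,2-diol, O[C@@H](C1CCCCC1)[C@@H](O)C1CCCCC1
Why: Borylation of a Grignard reagent and esterification with a C2-symmetric diol, which installs the chiral director for the next step.

**Step 5**
Reactants: 9 (4S,5S)-4,5-dicyclohexyl-2-ethenyl-1,3,2-dioxaborolane
Product: 11 (4S,5S)-2-[(1R)-1-chloroprop-2-en-1-yl]-4,5-dicyclohexyl-1,3,2-dioxaborolane, via dichloromethyl borate complex 10 (not isolated)
Conditions: CH2Cl2, n-BuLi, THF, −100 °C; then 9; ZnCl2, −100 → 25 °C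
Reagents that add atoms: dichloromethane, ClCCl
Why: Matteson homologation, in which ZnCl2-assisted 1,2-migration of the vinyl group displaces one of the two diastereotopic chlorides under control of the diol and sets the boron-bearing carbon (future C3) as R.

**Step 6**
Reactants: 11 (4S,5S)-2-[(1R)-1-chloroprop-2-en-1-yl]-4,5-dicyclohexyl-1,3,2-dioxaborolane and 12 ethynyltrimethylsilane
Product: 15 (4S,5S)-4,5-dicyclohexyl-2-[(3S)-5-(trimethylsilyl)pent-1-en-4-yn-3-yl]-1,3,2-dioxaborolane, via lithium (trimethylsilyl)acetylide 13 (not isolated), via alkynyl borate complex 14 (not isolated)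
Conditions: 12, n-BuLi, THF, −78 °C; then 11, −78 → 25 °C
Reagents that add atoms: none
Why: Matteson substitution, a stereospecific 1,2-metallate rearrangement in which the alkynyl group moves from boron to carbon with inversion and gives the (3S) α-alkynyl allylboronate.

**Step 7**
Reactants: 16 but-1-yne
Product: 17 (1E)-2-bromo-1-iodobut-1-ene
Conditions: IBr, CH2Cl2, −78 → 0 °C
Reagents that add atoms: iodine monobromide, IBr
Why: Electrophilic anti iodobromination of a terminal alkyne (iodonium opened by bromide at the internal carbon) gives the E isomer, with bromine trans to the iodine that C11 will later replace.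

**Step 8**
Reactants: 6 (3S,5R)-3-chloro-5-ethenyloxolan-2-ol and 15 (4S,5S)-4,5-dicyclohexyl-2-[(3S)-5-(trimethylsilyl)pent-1-en-4-yn-3-yl]-1,3,2-dioxaborolane
Product: 20 (3R,5S,6R,8Z)-5-chloro-11-(trimethylsilyl)undeca-1,8-dien-10-yne-3,6-diol, via open-chain hydroxy aldehyde 18 (not isolated), via borate ester 19 (not isolated)
Conditions: toluene, 4 Å MS, 40 °C; then N(CH2CH2OH)3
Reagents that add atoms: none
Why: Proposed new method: Z-selective, doubly stereocontrolled allylboration with an α-alkynyl allylboronate, in which lactol 6 opens to α-chloro aldehyde 18 and reacts with 15 through a closed six-membered (Zimmerman–Traxler) chair where the slim alkynyl substituent sits axial to avoid gauche strain with the dioxaborolane oxygens, so the new C3=C4 alkene is Z, while the (3S) boron-bearing centre transfers its chirality to the aldehyde face that is also the Cornforth-preferred one for the (S)-α-chloro aldehyde (matched pair), setting C6 as R (anti chlorohydrin), and allyl transfer through the vinyl terminus should outrun allenyl transfer through the silyl-blocked alkyne; the closest known reaction type is the Z-selective allylboration of aldehydes with α-chloro-, α-alkoxy- and α-alkyl-substituted allylboronates with 1,3-chirality transfer.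

**Step 9**
Reactants: 20 (3R,5S,6R,8Z)-5-chloro-11-(trimethylsilyl)undeca-1,8-dien-10-yne-3,6-diol
Product: 21 (2S,3R,5S,6R)-5-chloro-2-(iodomethyl)-6-[(2Z)-5-(trimethylsilyl)pent-2-en-4-yn-1-yl]oxan-3-ol
Conditions: I2, NaHCO3, MeCN, 0 °C
Reagents that add atoms: iodine, II
Why: Kinetic 6-exo iodoetherification, in which the C6 hydroxyl opens the iodonium ion of the terminal alkene at C10 and the free allylic C9 hydroxyl directs the 1,2-cis (C9–OH/C10–CH2I) outcome, as in hydroxyl-directed iodoetherifications of pent-4-ene-1,3-diols and electrophile-induced cyclisations of hept-1-enitols to α-C-glycosides, which fixes C10 and the 2,6-trans ring.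

**Step 10**
Reactants: 21 (2S,3R,5S,6R)-5-chloro-2-(iodomethyl)-6-[(2Z)-5-(trimethylsilyl)pent-2-en-4-yn-1-yl]oxan-3-ol and 17 (1E)-2-bromo-1-iodobut-1-ene
Product: 22 (2R,3R,5S,6R)-2-[(2E)-3-bromopent-2-en-1-yl]-5-chloro-6-[(2Z)-5-(trimethylsilyl)pent-2-en-4-yn-1-yl]oxan-3-ol
Conditions: 17 (3 equiv), NiBr2(dme) (10 mol %), 4,4'-di-tert-butyl-2,2'-bipyridine (12 mol %), Mn powder, DMA, 25 °C
Reagents that add atoms: none
Why: Nickel-catalysed reductive cross-electrophile (alkyl–alkenyl) coupling, in which zerovalent nickel inserts into the C–I bond of 17 much faster than into its hindered internal C–Br bond, the primary radical from 21 is captured at nickel, and reductive elimination forms C11–C12 with retention of alkene geometry, while the secondary chloride is inert and Mn (not Zn) avoids direct metal insertion and ring-opening β-elimination.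

**Step 11**
Reactants: 22 (2R,3R,5S,6R)-2-[(2E)-3-bromopent-2-en-1-yl]-5-chloro-6-[(2Z)-5-(trimethylsilyl)pent-2-en-4-yn-1-yl]oxan-3-ol
Product: 23 (2R,3S,5S,6R)-3-bromo-2-[(2E)-3-bromopent-2-en-1-yl]-5-chloro-6-[(2Z)-5-(trimethylsilyl)pent-2-en-4-yn-1-yl]oxane
Conditions: CBr4, P(n-Oct)3, toluene, 70 °C
Reagents that add atoms: carbon tetrabromide, BrC(Br)(Br)Br
Why: Appel-type bromination, in which bromide displaces the equatorial oxyphosphonium group at C9 by SN2 with inversion to give the bromide trans to C11 under non-ionising conditions that suppress participation of the ring oxygen.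

**Step 12**
Reactants: 23 (2R,3S,5S,6R)-3-bromo-2-[(2E)-3-bromopent-2-en-1-yl]-5-chloro-6-[(2Z)-5-(trimethylsilyl)pent-2-en-4-yn-1-yl]oxane
Product: 24 (2R,3S,5S,6R)-3-bromo-2-[(2E)-3-bromopent-2-en-1-yl]-5-chloro-6-[(2Z)-pent-2-en-4-yn-1-yl]oxane
Conditions: K2CO3, MeOH, 0 °C
Reagents that add atoms: none
Why: Base-catalysed methanolysis of the alkynyl–silicon bond (protodesilylation) frees the terminal alkyne without touching the alkyl and alkenyl halides.

**Compound list**
1 | (5R)-5-(hydroxymethyl)oxolan-2-one | OC[C@H]1CCC(=O)O1 | starting material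
2 | (2R)-5-oxooxolane-2-carbaldehyde | O=C[C@H]1CCC(=O)O1 | intermediate
3 | (5R)-5-ethenyloxolan-2-one | C=C[C@H]1CCC(=O)O1 | intermediate
4 | lithium enolate of 3 | C=C[C@H]1CC=C(O[Li])O1 | intermediate
5 | (3S,5R)-3-chloro-5-ethenyloxolan-2-one | C=C[C@H]1C[C@H](Cl)C(=O)O1 | intermediate
6 | (3S,5R)-3-chloro-5-ethenyloxolan-2-ol (anomeric mixture) | C=C[C@H]1C[C@H](Cl)C(O)O1 | intermediate
7 | vinylmagnesium bromide | C=C[Mg]Br | starting material
8 | ethenylboronic acid | C=CB(O)O | intermediate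
9 | (4S,5S)-4,5-dicyclohexyl-2-ethenyl-1,3,2-dioxaborolane | C=CB1O[C@@H](C2CCCCC2)[C@H](C2CCCCC2)O1 | intermediate
10 | lithium (dichloromethyl)(ethenyl) borate complex of the (4S,5S)-diol | [Li+].C=C[B-]1(C(Cl)Cl)O[C@@H](C2CCCCC2)[C@H](C2CCCCC2)O1 | intermediate
11 | (4S,5S)-2-[(1R)-1-chloroprop-2-en-1-yl]-4,5-dicyclohexyl-1,3,2-dioxaborolane | C=C[C@H](Cl)B1O[C@@H](C2CCCCC2)[C@H](C2CCCCC2)O1 | intermediate
12 | ethynyltrimethylsilane | C#C[Si](C)(C)C | starting material
13 | lithium (trimethylsilyl)acetylide | [Li]C#C[Si](C)(C)C | intermediate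
14 | lithium [(1R)-1-chloroprop-2-en-1-yl][(trimethylsilyl)ethynyl] borate complex of the (4S,5S)-diol | [Li+].C=C[C@H](Cl)[B-]1(C#C[Si](C)(C)C)O[C@@H](C2CCCCC2)[C@H](C2CCCCC2)O1 | intermediate
15 | (4S,5S)-4,5-dicyclohexyl-2-[(3S)-5-(trimethylsilyl)pent-1-en-4-yn-3-yl]-1,3,2-dioxaborolane | C=C[C@@H](C#C[Si](C)(C)C)B1O[C@@H](C2CCCCC2)[C@H](C2CCCCC2)O1 | intermediate
16 | but-1-yne | CCC#C | starting material
17 | (1E)-2-bromo-1-iodobut-1-ene | I/C=C(/Br)CC | intermediate
18 | (2S,4R)-2-chloro-4-hydroxyhex-5-enal | O=C[C@@H](Cl)C[C@@H](O)C=C | intermediate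
19 | (4S,5S)-2-{[(3R,5S,6R,8Z)-5-chloro-3-hydroxy-11-(trimethylsilyl)undeca-1,8-dien-10-yn-6-yl]oxy}-4,5-dicyclohexyl-1,3,2-dioxaborolane | C[Si](C)(C)C#C/C=C\C[C@@H](OB1O[C@@H](C2CCCCC2)[C@H](C2CCCCC2)O1)[C@@H](Cl)C[C@@H](O)C=C | intermediate
20 | (3R,5S,6R,8Z)-5-chloro-11-(trimethylsilyl)undeca-1,8-dien-10-yne-3,6-diol | C[Si](C)(C)C#C/C=C\C[C@@H](O)[C@@H](Cl)C[C@@H](O)C=C | intermediate
21 | (2S,3R,5S,6R)-5-chloro-2-(iodomethyl)-6-[(2Z)-5-(trimethylsilyl)pent-2-en-4-yn-1-yl]oxan-3-ol | C[Si](C)(C)C#C/C=C\C[C@H]1O[C@H](CI)[C@H](O)C[C@@H]1Cl | intermediate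
22 | (2R,3R,5S,6R)-2-[(2E)-3-bromopent-2-en-1-yl]-5-chloro-6-[(2Z)-5-(trimethylsilyl)pent-2-en-4-yn-1-yl]oxan-3-ol | C[Si](C)(C)C#C/C=C\C[C@H]1O[C@H](C/C=C(/Br)CC)[C@H](O)C[C@@H]1Cl | intermediate
23 | (2R,3S,5S,6R)-3-bromo-2-[(2E)-3-bromopent-2-en-1-yl]-5-chloro-6-[(2Z)-5-(trimethylsilyl)pent-2-en-4-yn-1-yl]oxane | C[Si](C)(C)C#C/C=C\C[C@H]1O[C@H](C/C=C(/Br)CC)[C@@H](Br)C[C@@H]1Cl | intermediate
24 | (2R,3S,5S,6R)-3-bromo-2-[(2E)-3-bromopent-2-en-1-yl]-5-chloro-6-[(2Z)-pent-2-en-4-yn-1-yl]oxane | C#C/C=C\C[C@H]1O[C@H](C/C=C(/Br)CC)[C@@H](Br)C[C@@H]1Cl | target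

**Step count**
Total steps: 12. Longest linear sequence: 8 (steps 1, 2, 3, 8, 9, 10, 11, 12; the boronate branch 4, 5, 6, 8–12 is equally long). Step 7 is a one-step side branch.

**Steps most likely to fail, with fallbacks**

Step 8 (the proposed new allylboration; Z/E ratio, facial match and allyl versus allenyl transfer are untested). The fallback sets out from 6, comes back at 22, and uses only known reaction types. Lactol 6 is allylated with pinacol allylboronate (toluene, 25 °C, Cornforth-controlled anti addition) to give (3R,5S,6R)-5-chloronona-1,8-diene-3,6-diol F1. Iodoetherification under the conditions of step 9 gives (2S,3R,5S,6R)-5-chloro-2-(iodomethyl)-6-(prop-2-en-1-yl)oxan-3-ol F2. The nickel coupling of step 10 with 17 gives (2R,3R,5S,6R)-2-[(2E)-3-bromopent-2-en-1-yl]-5-chloro-6-(prop-2-en-1-yl)oxan-3-ol F3. Z-selective cross-metathesis of the allyl group with 4-(trimethylsilyl)but-1-en-3-yne (second-generation Hoveyda–Grubbs catalyst, benzene, 40 °C) then gives 22, so the enyne is installed late by metathesis instead of by the boronate.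

Step 9 (wrong C10 epimer, or attack of iodine on the enyne). The fallback sets out from 20 and comes back at 21, closing the ring by epoxide opening instead of iodonium capture. Sharpless epoxidation of the allylic alcohol (Ti(OiPr)4, D-(−)-diisopropyl tartrate, t-BuOOH, CH2Cl2, −20 °C; matched case for the (R)-carbinol, erythro-selective) gives (1R,3S,4R,6Z)-3-chloro-1-[(2S)-oxiran-2-yl]-9-(trimethylsilyl)non-6-en-8-yne-1,4-diol F4. Acid-catalysed 6-exo opening (camphorsulfonic acid, CH2Cl2, 0 °C) by the C6 hydroxyl with inversion at C10 gives (2R,3R,5S,6R)-5-chloro-2-(hydroxymethyl)-6-[(2Z)-5-(trimethylsilyl)pent-2-en-4-yn-1-yl]oxan-3-ol F5. Selective iodination of the primary alcohol (I2, PPh3, imidazole, THF, 0 °C) gives 21.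

Step 10 (the bromo-iodo-alkene and the β-oxygenated iodide have not been shown together in this coupling; over-reaction at C–Br or reduction of the iodide are possible). The fallback sets out from 21 and comes back at 22, replacing the reductive coupling by a boron-based palladium coupling. Radical borylation of the iodide (B2cat2, DMA, blue light) gives (2R,3R,5S,6R)-2-[(1,3,2-benzodioxaborol-2-yl)methyl]-5-chloro-6-[(2Z)-5-(trimethylsilyl)pent-2-en-4-yn-1-yl]oxan-3-ol F6, which is not isolated. Aqueous work-up hydrolyses it to {[(2R,3R,5S,6R)-5-chloro-3-hydroxy-6-[(2Z)-5-(trimethylsilyl)pent-2-en-4-yn-1-yl]oxan-2-yl]methyl}boronic acid F7. Silver-promoted Suzuki–Miyaura coupling with 17 at its C–I bond (PdCl2(dppf), Ag2O, K2CO3, THF, 70 °C, anhydrous so the alkynylsilane survives) gives 22.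

**Further compounds**
F1 | step 8 | (3R,5S,6R)-5-chloronona-1,8-diene-3,6-diol | C=CC[C@@H](O)[C@@H](Cl)C[C@@H](O)C=C
F2 | step 8 | (2S,3R,5S,6R)-5-chloro-2-(iodomethyl)-6-(prop-2-en-1-yl)oxan-3-ol | C=CC[C@H]1O[C@H](CI)[C@H](O)C[C@@H]1Cl
F3 | step 8 | (2R,3R,5S,6R)-2-[(2E)-3-bromopent-2-en-1-yl]-5-chloro-6-(prop-2-en-1-yl)oxan-3-ol | C=CC[C@H]1O[C@H](C/C=C(/Br)CC)[C@H](O)C[C@@H]1Cl
F4 | step 9 | (1R,3S,4R,6Z)-3-chloro-1-[(2S)-oxiran-2-yl]-9-(trimethylsilyl)non-6-en-8-yne-1,4-diol | C[Si](C)(C)C#C/C=C\C[C@@H](O)[C@@H](Cl)C[C@@H](O)[C@@H]1CO1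
F5 | step 9 | (2R,3R,5S,6R)-5-chloro-2-(hydroxymethyl)-6-[(2Z)-5-(trimethylsilyl)pent-2-en-4-yn-1-yl]oxan-3-ol | C[Si](C)(C)C#C/C=C\C[C@H]1O[C@H](CO)[C@H](O)C[C@@H]1Cl
F6 | step 10 | (2R,3R,5S,6R)-2-[(1,3,2-benzodioxaborol-2-yl)methyl]-5-chloro-6-[(2Z)-5-(trimethylsilyl)pent-2-en-4-yn-1-yl]oxan-3-ol | C[Si](C)(C)C#C/C=C\C[C@H]1O[C@H](CB2Oc3ccccc3O2)[C@H](O)C[C@@H]1Cl
F7 | step 10 | {[(2R,3R,5S,6R)-5-chloro-3-hydroxy-6-[(2Z)-5-(trimethylsilyl)pent-2-en-4-yn-1-yl]oxan-2-yl]methyl}boronic acid | C[Si](C)(C)C#C/C=C\C[C@H]1O[C@H](CB(O)O)[C@H](O)C[C@@H]1Cl
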